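All runs come from a simulation with made-up constants.

Two questions stood on this flask: how long the chains were at 12 min, and how much free monomer had reacted by then.

| setting | zeta | beta | flask |
|---|---|---|---|
| free monomer | 10 mM (fed, over 12 min) | 10 mM (fed, over 12 min) | 10 mM (fed, over 12 min) |
| initiator | 0.81 mM | 1.6 mM | 0.81 mM |
| remark | the very flask that is asked about, followed so far | run made earlier |  |
| time |  |  | 12 min |

| run | time / min | monomer in chains / % | free monomer / % |
|---|---|---|---|
| zeta | 1.50 | 0.1 | 12.2 |
| zeta | 3.00 | 0.6 | 24.2 |
| zeta | 5.00 | 2.0 | 39.5 |
| zeta | 6.00 | 3.0 | 46.4 |
| beta | 1.33 | 0.2 | 10.7 |
| beta | 2.50 | 0.2 | 19.4 |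
| beta | 4.00 | 2.8 | 31.0 |
| beta | 5.00 | 3.7 | 37.9 |

(readings scatter by 0.3 percentage points)

- average number of monomer units in a chain (chains begun, living or dead) at 12 min
- part of the free monomer that has reacted at 12 min

- the average divides the monomer in chains by the number of chains begun, living and dead together
- the earlier runs do not show the number of chains; that part of a forecast is a guess
- percentages count the whole charge, also what has not yet gone in

I turned the question round: what would the zeta readings show if the chains stayed near one unit, every uptake being a start (initiation)? Free monomer rose with time under the feed, so with the initiator held at its charge, uptake by starts would go as time squared, and going from 3.00 min to 6.00 min would multiply monomer in chains by 4. The readings gave 5.00, a loose figure, with a scatter of 0.3 percentage points on 0.6%.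

So I put that first answer back in. Ends made as time squared, taking up free monomer that rises with time, add an uptake going as time to the fourth, and growth (propagation) stands to starts as the square of time over T. Read off that loose ratio, the crossing time T came to 9.95 min, the moment at which growth has taken up as much as starts. Short chains would need T far beyond 12 min, but it lay below that. Beta, with twice the initiator, held 3.7% at 5.00 min where zeta held 2.0%, so I scaled uptake with initiator and left T free of it.

Scaled from 6.00 min, I reckoned 21.6% reacted. Its start part, 0.880 mM, asked for more than the 0.81 mM of initiator charged. Going round again with the initiator running down, I got 0.537 mM of chains begun. Dividing the whole reckoned uptake, left as it stood, by those chains made 4.02 units.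

The forecast gave 2.3 units (1.6 to 3.6) and 12% (9.5% to 15.5%), reasoning “so initiation must be slow and much initiator is still unused”.

The flask gave 4.95 units and 24.9% reacted.

    monomer in chains + living end → free monomer + living end, rate k1*[living end] as long as [monomer in chains] is above zero (k = 0.00440 /s)
    free monomer + living end → monomer in chains + living end, rate k2*[living end]*[free monomer] (k = 2.90 /M/s)
    free monomer + initiator → living end + monomer in chains (k = 0.310 /M/s)

At 12 min the flask still held 38% of its initiator. At 6.00 min, T gave 1.36 units on this flask, which held 1.76. For the flask with 2.0 mM of initiator, T and the scaling gave 53.3% reacted, and that flask gave 45.4%.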